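I decided to reckon with what target has not taken instead of what it has made: the odds, target over the remainder of the charge, y/(1−y).

| flask | solid substrate | coupling partner | protic impurity | temperature | remark | time |
|---|---|---|---|---|---|---|
| Tuesday's | 0.54 M | 0.594 M | 0.0108 M | 0 °C | the very flask that is asked about, followed so far |  |
| Monday's | 0.54 M | 0.594 M | 0.0108 M | 6 °C | run made earlier |  |
| flask | 0.54 M | 0.594 M | 0.0108 M | 0 °C |  | 2.5 h |

- Tuesday's (time / h: target / %): 0.333: 3.5; 0.667: 5.6; 1.00: 6.5; 1.33: 8.6; 2.00: 9.0; 2.50: 9.9
- Monday's (time / h: target / %): 0.333: 6.0; 0.667: 9.8; 1.00: 12.0; 1.33: 14.6; 2.00: 16.3; 2.50: 16.0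

(scatter of a reading: 0.5 percentage points)

- percent here means solid substrate units held: one side product counts as two
- what is said of target includes idle adduct
- solid substrate is a solid; its amount is given per volume of the solution
- additions bring no volume worth counting
- the numbers in the tables scatter by 0.5 percentage points (one standard deviation)
- what may be going on: dissolved substrate + target -> side product; coupling partner + protic impurity -> quenched reagent; target <-> isomer of the product; solid substrate <-> dissolved substrate; dissolved substrate + coupling partner -> target; coupling partner + target <-> idle adduct
- at the start none of the solid substrate is in solution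

- gamma: at 2.5 h add coupling partner, 100% of the amount charged, then wait 50 min
- theta: change nothing and wait 50 min more
- alpha: at 2.5 h raise the temperature by 15 K, then wait 50 min

* target, in percent of the solid substrate first charged, at 2.5 h
* what to do for the largest gain in target; "none" if nothing gains more than 2 percentage points (gamma / theta / alpha / none)
* target present, in percent of the solid substrate first charged, after gamma
* target present, in percent of the solid substrate first charged, after theta

First doubt: had the readings stopped moving? Tuesday's last two differ by 0.9 percentage points and Monday's by −0.3 points, while the difference of two readings scatters by 0.71 points. So I treated both as level, averaged each pair, and read 9.45% for Tuesday's flask and 16.1% for Monday's. The first is my figure for now, and I expected waiting to gain little.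

Monday's level stood higher than Tuesday's, which looks like thermodynamic control. Scaling percent by their ratio over 15 K, against the 6.00 K between the runs, gives 36.1%. But a plain ratio has no ceiling, and percent has one. Odds have none to run into, so I took 0.104 and 0.193, whose quotient is 1.85, the odds factor per 6.00 K. Applied over 15 K, it gives 32.6%.

Next objection: 50 min may be too short. Monday's reading at 1.00 h, later than 50 min, still lacked 25.7% of the level I read, so this shortfall errs on the kind side. Leaving that fraction of the climb undone gives 26.6%, still a gain far above the margin. Both runs had the same partner charge, so this reckoning gives no number for gamma.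

The forecast gave 9.9% now, 10.5% after theta, 15% after gamma, and chose alpha: “This is the biggest gain, though an extrapolation.”

The flask gave 9.53%, then 9.56% after theta and 13.4% after gamma, and alpha gained most, 26 points. Free target and isomer of the product relax, by that step alone, with a half-life of 0.791 min, short against 2.5 h, and at 2.50 h the isomer held 69.9%. Starting from 9.53%, with the climb taken as complete, the factor 1.85 gives a gain of 23 points for alpha, against the 26 points found.

    dissolved substrate + target → side product (k = 0.00330 L mol⁻¹ s⁻¹, Ea = 45.0 kJ mol⁻¹)
    coupling partner + protic impurity → quenched reagent (k = 0.0280 L mol⁻¹ s⁻¹, Ea = 42.0 kJ mol⁻¹)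
    target ⇌ isomer of the product (K = 8.10, k = 0.0130 s⁻¹, Ea = 85.0 kJ mol⁻¹, ΔH = −79.0 kJ mol⁻¹)
    solid substrate ⇌ dissolved substrate, rate k4*(cs4 - [dissolved substrate]) while solid is left; crystals form when [dissolved substrate] > cs4 (solubility = 0.0730 M, k = 0.00230 s⁻¹)
    dissolved substrate + coupling partner → target (k = 0.00440 L mol⁻¹ s⁻¹, Ea = 43.0 kJ mol⁻¹)
    coupling partner + target ⇌ idle adduct, settled at all times (K = 0.820 L mol⁻¹, ΔH = 3.00 kJ mol⁻¹)
    (constants at 0 °C)

For the repeat at 15 °C, 1.85 on Tuesday's odds gives 32.6%. At 2.50 h that flask held 27.9% of target, with side product at 38.9%.

The data were generated by integration for an exercise, and the scatter is random.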